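Time was what the two earlier runs let me compare: over their first readings, the teal run made left-handed product 4.02 times as fast as the blue run, and it held 4.06 times the reagent. I read this, within the scatter, as first order in reagent. Both runs held the same catalyst and impurity, however, so neither could speak about catalyst.

| flask | left-handed substrate | right-handed substrate | reagent | free catalyst | impurity | remark |
|---|---|---|---|---|---|---|
| blue | 0.053 M | 0.053 M | 0.032 M | 26 µM | 3.9 µM | run made earlier |
| teal | 0.053 M | 0.053 M | 0.13 M | 26 µM | 3.9 µM | run made earlier |
| flask | 0.053 M | 0.053 M | 0.0636 M | 26 µM | 3.9 µM |  |

| run | time / s | left-handed product / % |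
|---|---|---|
| blue | 15.0 | 4.1 |
| blue | 30.0 | 7.2 |
| blue | 50.0 | 11.2 |
| blue | 60.0 | 12.5 |
| blue | 80.0 | 14.8 |
| blue | 90.0 | 16.8 |
| blue | 120 | 18.8 |
| teal | 10.0 | 11.0 |
| teal | 20.0 | 18.9 |
| teal | 30.0 | 25.0 |
| teal | 50.0 | 34.2 |
| teal | 80.0 | 43.0 |
| teal | 90.0 | 43.9 |
| teal | 120 | 46.8 |

(readings scatter by 0.5 percentage points)

- free catalyst is single-handed; left-handed substrate and right-handed substrate are mirror images of each other, charged as a racemate, each of them at the stated concentration
- no earlier run changes the charge of free catalyst; that part of a forecast is a guess

- apparent order in reagent when 10% of the left-handed substrate and right-handed substrate together are converted (percent change of the rate of making left-handed product for one percent more reagent charged)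
- apparent order in free catalyst when 10% of the left-handed substrate and right-handed substrate together are converted (percent change of the rate of making left-handed product for one percent more free catalyst charged)
- factor on the rate of making left-handed product when 10% of the left-handed substrate and right-handed substrate together are converted if free catalyst is charged twice over

The bench rule says that a reaction is first order in its catalyst, which would give an order of 1 and a factor of 2 on doubling the charge. I applied it and then looked for its border. The rule stops working once a fixed amount is taken from the charge, and the ratio [impurity]/[free catalyst] was 15.0%, which is too large to ignore.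

I guessed that each impurity removes one free catalyst for good, as a poison does. My working-share factor in the new flask was then 1.18: the charge divided by what remains of it to work after the fixed loss. A rate proportional to that remainder has this factor as its apparent order. Doubling the charge gave me a factor of 2.18. For reagent, the fixed loss at 10% conversion was 0.0106 M, so the same reckoning gave an order of 1.20.

The forecast gave 1.2 for reagent, then 1.1 and 2.15 for catalyst, with the remark “Catalyst is not tested by any run.” Its reagent order stood with mine, but its catalyst numbers lay below my own.

The flask gave 1.2, 1.2 and 2.18.

    reagent + catalyst intermediate B → free catalyst + right-handed product (k = 37.0 M⁻¹ s⁻¹)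
    free catalyst + left-handed substrate ⇌ catalyst intermediate A (K = 20.0 M⁻¹, k = 1.50 × 10⁵ M⁻¹ s⁻¹)
    free catalyst + right-handed substrate ⇌ catalyst intermediate B (K = 11.0 M⁻¹, k = 14000 M⁻¹ s⁻¹)
    free catalyst + impurity → spent catalyst (k = 2.20 × 10⁵ M⁻¹ s⁻¹)
    reagent + catalyst intermediate A → free catalyst + left-handed product (k = 1100 M⁻¹ s⁻¹)

After 0.200 min the flask held 0% of its impurity, and spent catalyst stood at 15.0% of the catalyst charged. The largest single effect on the rate at 10% conversion is the backward run from catalyst intermediate B to free catalyst and right-handed substrate: in the same run without it, the rate was 0.00958 times the actual one. The capture of free catalyst by impurity is a further part of why that rate stands where it does. The proof is a second flask, the same run with that step taken away. Against a working-share factor of 1.18, that flask ran at 1.18 times the actual rate.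

All runs were computed with constants of no real substance, and the scatter is random.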